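Elm is the flask asked about. Follow it to 4.0 d.

| setting | elm | birch | flask |
|---|---|---|---|
| starting material | 12 mM | 12 mM | 12 mM |
| reagent in the second phase | 12 mM | 18 mM | 12.0 mM |
| protic impurity | 12 mM | 12 mM | 12.0 mM |
| remark | the very flask that is asked about, followed so far | run made earlier |  |
| time |  |  | 4.0 d |
| volume of the second phase over the first |  |  | 1.0 |

| run | time / h | target / % |
|---|---|---|
| elm | 5.00 | 2.7 |
| elm | 10.0 | 6.7 |
| elm | 15.0 | 8.0 |
| elm | 20.0 | 12.9 |
| elm | 25.0 | 13.8 |
| elm | 30.0 | 17.4 |
| birch | 6.00 | 5.1 |
| birch | 12.0 | 10.3 |
| birch | 20.0 | 18.2 |
| birch | 25.0 | 20.5 |
| birch | 30.0 | 26.1 |
| birch | 40.0 | 30.3 |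

(standard deviation of a reading: 1 percentage point)

- in the second phase: reagent in the second phase; everything else is in the first
- charges count per volume of the first phase; a concentration in a rate is the amount of a species over the volume of its own phase; every rate counts per litre of the first phase
- the analysis behind the earlier runs scatters by 1 percentage point, standard deviation
- the earlier runs hold the two phases in the same ratio of volumes as the flask asked about

* the target standing at 4.0 d, as a percentage of the starting material charged
* the change that raises the amount of target at 4.0 d, in percent of the starting material charged most ("none" if none brings more than 2 percentage points) (south-west / east / none)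
* amount of target at 4.0 d, in percent of the starting material charged, after east

Start with the main step. At 30.0 h, elm reads 17.4 % and birch reads 26.1 %. Their ratio is 1.50, and the ratio of reagent charges is 1.50. So take the rate as first order in the reagent in the second phase. In elm, the fraction of the reagent charge becoming target each hour reads 0.00580 /h. Call this pseudo-first-order constant the supply coefficient. Run it straight for 4.0 d: that gives 55.7 %.

Now add reagent loss. The curve bends to 42.7 %.

Now look at the bend in birch. Its opening slope reads 0.00870 /h. Its last 10.0 h read 0.00420 /h, about half of that, within the scatter. Counted by the target made, birch still holds 0.798 of its reagent, more than that slope ratio of 0.483. So assume the protic impurity is taking the starting material. Let the slope keep halving each such interval. Birch then gets a window of 41.8 h at full supply. Elm has the same impurity charge, so carry the window over. My reckoning for elm is 24.2 %. South-west doubles the reagent charge and leaves the supply coefficient as it stands. East doubles the coefficient, if transfer sets it. Each doubles the hourly supply in this reckoning, so expect each to gain over 2 percentage points.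

The forecast gives 38 %, range 30 % to 45 %. It picks south-west and puts east at 52 %, range 39 % to 63 %. Its ground: “Starting-material depletion seems to matter little”. My number for elm stands lower.

Elm gives 27.9 %. The best change is south-west, with 9.8 points against 8.2 points for east, which reaches 36.2 %.

    starting material + protic impurity → quenched substrate (k = 6.90 /M/h)
    reagent in the reaction phase ⇌ reagent in the second phase, rate k2*([reagent in the reaction phase] - [reagent in the second phase]/K2) per volume of the first phase (partition coefficient = 2.70, kL = 0.0180 /h)
    reagent in the reaction phase ⇌ dormant form (K = 22.0, k = 0.00970 /h)
    starting material + reagent in the reaction phase → target (k = 230 /M/h)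

At 4.00 d, elm holds 0 % starting material and 72.1 % quenched substrate. Divide the target by the supply coefficient: elm got 48.1 h of supply. A neighbour charged with 4.00 equiv of protic impurity gives 5.49 %, worth 9.47 h.

The numbers in the tables were computed from invented constants.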